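**Plan**
- Retrosynthesis: the isobutyrate on the phenol oxygen, the pentanoate on the side-chain CH2O and a silyl ether on the benzylic alcohol are cut first; next the O-CH2 bond of the oxirane (primary tosylate of a 1,2-diol), and the CH2OH arm is traced back to a vinyl group.
- With that arm as vinyl, the tertiary benzylic C-O bond at the quaternary carbon is allylic, so palladium can break it and form it again. This bond and one O-C(=O) bond of a 1,3-dioxolan-2-one ring are cut, back to a racemic 2-aryl-2-vinyloxirane and CO2.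
- The racemic oxirane is cut at the quaternary C-vinyl bond (vinyl Grignard) and at the aryl-C(=O) bond (aryllithium and a chloroacetamide).
- Forward: arene, chloroketone, racemic oxirane ring, dioxolanone ring, diol, oxirane ring closed again on the primary carbon, vinyl cut to CH2OH, pentanoate, aryl silyl ether exchanged for isobutyrate, benzylic alcohol freed.
- Stereochemistry: the single stereocenter comes from the chiral diphosphine in the palladium step; afterwards no bond to that carbon is broken.

Key step: step 6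

Assumption: the (1R,2R) antipode of the ligand is assumed to lead to (R)-14; the configuration is set by the catalyst alone, so the (1S,2S) antipode is used instead if the sense of induction on this aryl-substituted oxirane is the opposite.

Abbreviations in names: Ar = 4-[(tert-butyldimethylsilyloxy)methyl]-2-(triisopropylsilyloxy)phenyl; Ar' = 4-[(tert-butyldimethylsilyloxy)methyl]-2-(2-methylpropanoyloxy)phenyl.

**Step 1**
Reactants: 1 methyl 4-bromo-3-hydroxybenzoate
Product: 2 methyl 4-bromo-3-(triisopropylsilyloxy)benzoate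
Conditions: i-Pr3SiCl, imidazole, DMF, rt
Reagents that add atoms: triisopropylsilyl chloride, CC(C)[Si](Cl)(C(C)C)C(C)C
Why: Imidazole-promoted O-silylation of the phenol; the bulky triisopropylsilyl group is chosen because it should resist the 1,3 shift from oxygen to carbon at the later aryllithium stage and brief K2CO3/MeOH treatment, yet leave with fluoride at the end.

**Step 2**
Reactants: 2 methyl 4-bromo-3-(triisopropylsilyloxy)benzoate
Product: 3 [4-bromo-3-(triisopropylsilyloxy)phenyl]methanol
Conditions: i-Bu2AlH, CH2Cl2, -78 to 0 °C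
Reagents that add atoms: none
Why: Hydride reduction of the benzoate ester to the benzyl alcohol, which should leave the aryl bromide and the aryl silyl ether untouched.

**Step 3**
Reactants: 3 [4-bromo-3-(triisopropylsilyloxy)phenyl]methanol
Product: 4 tert-butyl{[4-bromo-3-(triisopropylsilyloxy)phenyl]methoxy}dimethylsilane
Conditions: t-BuMe2SiCl, imidazole, CH2Cl2, rt
Reagents that add atoms: tert-butyldimethylsilyl chloride, CC(C)(C)[Si](C)(C)Cl
Why: Standard silyl ether formation on the primary alcohol; an alkyl silyl ether is cleaved by fluoride much more slowly than the aryl silyl ether, which allows the two to be removed in turn.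

**Step 4**
Reactants: 4 tert-butyl{[4-bromo-3-(triisopropylsilyloxy)phenyl]methoxy}dimethylsilane; 5 2-chloro-N-methoxy-N-methylacetamide
Product: 8 2-chloro-1-Ar-ethan-1-one, via aryllithium 6 (not isolated), via lithium hemiaminal adduct 7 (not isolated)
Conditions: n-BuLi, THF, -78 °C; then 5, -78 °C; aq. NH4Cl
Reagents that add atoms: none
Why: Bromine-lithium exchange followed by a Weinreb ketone synthesis, in which the chelated tetrahedral adduct 7 survives until work-up so that the chloroketone is not attacked a second time.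

**Step 5**
Reactants: 8 2-chloro-1-Ar-ethan-1-one; 9 vinylmagnesium bromide
Product: 12 racemic 2-Ar-2-vinyloxirane, via bromomagnesium alkoxide 10 (not isolated), via chlorohydrin 11 (not isolated)
Conditions: CH2=CHMgBr, THF, -78 °C; then MeOH, K2CO3, -78 °C to rt
Reagents that add atoms: none
Why: Grignard 1,2-addition to the ketone and base-induced 3-exo-tet closure of the chlorohydrin (Williamson-type) should give the oxirane as a racemate, the magnesium being quenched by methanol before the acid-sensitive oxirane forms.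

**Step 6**
Reactants: 12 racemic 2-Ar-2-vinyloxirane; 13 carbon dioxide
Product: 14 (4R)-4-Ar-4-vinyl-1,3-dioxolan-2-one
Conditions: Pd2(dba)3·CHCl3 (2.5 mol%), (1R,2R)-N,N'-bis[2-(diphenylphosphino)benzoyl]cyclohexane-1,2-diamine (7.5 mol%), CO2 (1 atm), CH2Cl2, 0 °C to rt
Reagents that add atoms: none
Why: Zerovalent palladium opens the allylic tertiary C-O bond of either enantiomer of 12 to a zwitterionic π-allylpalladium alkoxide, the alkoxide adds to CO2, and the carbonate oxygen returns to the aryl-bearing allyl terminus. The closest known reaction type is the palladium-catalysed dynamic kinetic asymmetric addition of CO2 or hydrogencarbonate to 2-methyl-2-vinyloxirane, together with the palladium-catalysed insertion of CO2 into vinyloxiranes in general. The dioxolanone ring closes in the 5-exo mode on the proximal allyl carbon, the only alternative for the tethered oxygen being a 7-endo attack at the CH2 terminus. The quaternary stereocenter is set by the chiral diphosphine: the two diastereomeric π-allyl complexes interconvert through the σ-allyl at the unsubstituted CH2 terminus faster than they cyclise, and the ligand pocket lets one of them close faster. The step needs attack at the substituted terminus and one enantiomer from a racemate; the carbonate tether secures the first, the crowded aryl-bearing terminus, which slows ring closure relative to equilibration, secures the second, and a CO2 atmosphere with a stop at full conversion of 12 should keep 14 from ionising again.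

**Step 7**
Reactants: 14 (4R)-4-Ar-4-vinyl-1,3-dioxolan-2-one
Product: 15 (2R)-2-Ar-but-3-ene-1,2-diol
Conditions: K2CO3 (cat.), MeOH, 0 °C
Reagents that add atoms: none
Why: Base-catalysed methanolysis (transesterification) of the cyclic carbonate frees the diol without touching the stereocenter, and it is placed before any ester is in the molecule.

**Step 8**
Reactants: 15 (2R)-2-Ar-but-3-ene-1,2-diol
Product: 17 (2R)-2-Ar-2-vinyloxirane, via primary tosylate 16 (not isolated)
Conditions: TsCl, Et3N, Bu2SnO (cat.), CH2Cl2, 0 °C to rt; then K2CO3, MeOH, rt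
Reagents that add atoms: none
Why: Tin-catalysed sulfonylation should pick the primary hydroxyl of the 1,2-diol and the tertiary oxygen then displaces the tosylate in a 3-exo-tet Williamson closure, so no bond to the stereocenter is broken and 17 keeps the configuration of 14.

**Step 9**
Reactants: 17 (2R)-2-Ar-2-vinyloxirane
Product: 20 [(2S)-2-Ar-oxiran-2-yl]methanol, via ozonide 18 (not isolated), via epoxy aldehyde 19 (not isolated)
Conditions: O3, CH2Cl2, -78 °C; PPh3, -78 to 0 °C; then NaBH4, MeOH, -40 to 0 °C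
Reagents that add atoms: ozone, [O-][O+]=O
Why: Ozonolysis with reductive work-up cuts the vinyl group to the aldehyde, which borohydride reduces at once; the stereocenter is not involved (the descriptor changes only through the priority rules) and a Payne rearrangement of 20 would return the same enantiomer.

**Step 10**
Reactants: 20 [(2S)-2-Ar-oxiran-2-yl]methanol
Product: 21 [(2R)-2-Ar-oxiran-2-yl]methyl pentanoate
Conditions: (n-BuCO)2O, Et3N, DMAP (cat.), CH2Cl2, 0 °C
Reagents that add atoms: pentanoic anhydride, CCCCC(=O)OC(=O)CCCC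
Why: DMAP-catalysed O-acylation of the primary alcohol with the anhydride, which avoids the chloride and acid that could open the tertiary benzylic oxirane.

**Step 11**
Reactants: 21 [(2R)-2-Ar-oxiran-2-yl]methyl pentanoate
Product: 23 5-[(tert-butyldimethylsilyloxy)methyl]-2-[(2R)-2-(pentanoyloxymethyl)oxiran-2-yl]phenyl 2-methylpropanoate, via caesium phenoxide 22 (not isolated)
Conditions: CsF, (i-PrCO)2O (excess), DMF, 0 °C to rt
Reagents that add atoms: isobutyric anhydride, CC(C)C(=O)OC(=O)C(C)C
Why: Fluoride-induced cleavage of the aryl Si-O bond, much faster than that of the alkyl silyl ether, with acylation in the same flask: the excess anhydride should trap the phenoxide as it forms, before it can attack the neighbouring oxirane.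

**Step 12**
Reactants: 23 5-[(tert-butyldimethylsilyloxy)methyl]-2-[(2R)-2-(pentanoyloxymethyl)oxiran-2-yl]phenyl 2-methylpropanoate
Product: 24 5-(hydroxymethyl)-2-[(2R)-2-(pentanoyloxymethyl)oxiran-2-yl]phenyl 2-methylpropanoate
Conditions: Et3N·3HF, MeCN, 0 °C to rt
Reagents that add atoms: none
Why: Fluoride-mediated desilylation with a nearly neutral reagent should free the benzylic alcohol without base that could move the aryl ester and without acid strong enough to open the oxirane.

**Compound list**
1 | methyl 4-bromo-3-hydroxybenzoate | COC(=O)c1ccc(Br)c(O)c1 | starting material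
2 | methyl 4-bromo-3-(triisopropylsilyloxy)benzoate | COC(=O)c1ccc(Br)c(O[Si](C(C)C)(C(C)C)C(C)C)c1 | intermediate
3 | [4-bromo-3-(triisopropylsilyloxy)phenyl]methanol | OCc1ccc(Br)c(O[Si](C(C)C)(C(C)C)C(C)C)c1 | intermediate
4 | tert-butyl{[4-bromo-3-(triisopropylsilyloxy)phenyl]methoxy}dimethylsilane | CC(C)(C)[Si](C)(C)OCc1ccc(Br)c(O[Si](C(C)C)(C(C)C)C(C)C)c1 | intermediate
5 | 2-chloro-N-methoxy-N-methylacetamide | CON(C)C(=O)CCl | starting material
6 | {4-[(tert-butyldimethylsilyloxy)methyl]-2-(triisopropylsilyloxy)phenyl}lithium | [Li]c1ccc(CO[Si](C)(C)C(C)(C)C)cc1O[Si](C(C)C)(C(C)C)C(C)C | intermediate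
7 | lithium 2-chloro-1-[methoxy(methyl)amino]-1-Ar-ethan-1-olate (tetrahedral adduct) | CON(C)C(CCl)(O[Li])c1ccc(CO[Si](C)(C)C(C)(C)C)cc1O[Si](C(C)C)(C(C)C)C(C)C | intermediate
8 | 2-chloro-1-{4-[(tert-butyldimethylsilyloxy)methyl]-2-(triisopropylsilyloxy)phenyl}ethan-1-one | O=C(CCl)c1ccc(CO[Si](C)(C)C(C)(C)C)cc1O[Si](C(C)C)(C(C)C)C(C)C | intermediate
9 | vinylmagnesium bromide | C=C[Mg]Br | starting material
10 | bromomagnesium 1-chloro-2-Ar-but-3-en-2-olate (racemic) | C=CC(CCl)(O[Mg]Br)c1ccc(CO[Si](C)(C)C(C)(C)C)cc1O[Si](C(C)C)(C(C)C)C(C)C | intermediate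
11 | racemic 1-chloro-2-Ar-but-3-en-2-ol | C=CC(O)(CCl)c1ccc(CO[Si](C)(C)C(C)(C)C)cc1O[Si](C(C)C)(C(C)C)C(C)C | intermediate
12 | racemic 2-{4-[(tert-butyldimethylsilyloxy)methyl]-2-(triisopropylsilyloxy)phenyl}-2-vinyloxirane | C=CC1(c2ccc(CO[Si](C)(C)C(C)(C)C)cc2O[Si](C(C)C)(C(C)C)C(C)C)CO1 | intermediate
13 | carbon dioxide | O=C=O | starting material
14 | (4R)-4-{4-[(tert-butyldimethylsilyloxy)methyl]-2-(triisopropylsilyloxy)phenyl}-4-vinyl-1,3-dioxolan-2-one | C=C[C@@]1(c2ccc(CO[Si](C)(C)C(C)(C)C)cc2O[Si](C(C)C)(C(C)C)C(C)C)COC(=O)O1 | intermediate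
15 | (2R)-2-Ar-but-3-ene-1,2-diol | C=C[C@@](O)(c1ccc(CO[Si](C)(C)C(C)(C)C)cc1O[Si](C(C)C)(C(C)C)C(C)C)CO | intermediate
16 | (2R)-2-Ar-2-hydroxybut-3-en-1-yl 4-methylbenzenesulfonate | C=C[C@@](O)(c1ccc(CO[Si](C)(C)C(C)(C)C)cc1O[Si](C(C)C)(C(C)C)C(C)C)COS(=O)(=O)c1ccc(C)cc1 | intermediate
17 | (2R)-2-Ar-2-vinyloxirane | C=C[C@@]1(c2ccc(CO[Si](C)(C)C(C)(C)C)cc2O[Si](C(C)C)(C(C)C)C(C)C)CO1 | intermediate
18 | 3-[(2R)-2-Ar-oxiran-2-yl]-1,2,4-trioxolane (ozonide, trioxolane carbon unassigned) | C1(OOCO1)[C@@]2(c3ccc(CO[Si](C)(C)C(C)(C)C)cc3O[Si](C(C)C)(C(C)C)C(C)C)CO2 | intermediate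
19 | (2R)-2-Ar-oxirane-2-carbaldehyde | O=C[C@@]1(c2ccc(CO[Si](C)(C)C(C)(C)C)cc2O[Si](C(C)C)(C(C)C)C(C)C)CO1 | intermediate
20 | [(2S)-2-Ar-oxiran-2-yl]methanol | OC[C@@]1(c2ccc(CO[Si](C)(C)C(C)(C)C)cc2O[Si](C(C)C)(C(C)C)C(C)C)CO1 | intermediate
21 | [(2R)-2-Ar-oxiran-2-yl]methyl pentanoate | CCCCC(=O)OC[C@@]1(c2ccc(CO[Si](C)(C)C(C)(C)C)cc2O[Si](C(C)C)(C(C)C)C(C)C)CO1 | intermediate
22 | caesium 5-[(tert-butyldimethylsilyloxy)methyl]-2-[(2R)-2-(pentanoyloxymethyl)oxiran-2-yl]phenolate | CCCCC(=O)OC[C@@]1(c2ccc(CO[Si](C)(C)C(C)(C)C)cc2[O-])CO1.[Cs+] | intermediate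
23 | 5-[(tert-butyldimethylsilyloxy)methyl]-2-[(2R)-2-(pentanoyloxymethyl)oxiran-2-yl]phenyl 2-methylpropanoate | CCCCC(=O)OC[C@@]1(c2ccc(CO[Si](C)(C)C(C)(C)C)cc2OC(=O)C(C)C)CO1 | intermediate
24 | 5-(hydroxymethyl)-2-[(2R)-2-(pentanoyloxymethyl)oxiran-2-yl]phenyl 2-methylpropanoate (CNP0243215.1) | CCCCC(=O)OC[C@@]1(c2ccc(CO)cc2OC(=O)C(C)C)CO1 | target

**Totals**
Total step count: 12. Longest linear sequence: 12 steps (1 to 24).

**Steps most likely to fail**

Step 11. The phenoxide set free by fluoride may open the neighbouring oxirane (attack on its CH2 or quinone-methide-type ring opening) before it is acylated, or the benzylic silyl ether may be lost alongside. The fallback installs the aryl ester before the oxirane exists.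
- It sets out from diol 15: the tosylation of step 8 is stopped at tosylate 16, which is isolated.
- Buffered fluoride (Bu4NF/AcOH, THF, 0 °C) should free the phenol (2R)-2-hydroxy-2-{2-hydroxy-4-[(tert-butyldimethylsilyloxy)methyl]phenyl}but-3-en-1-yl 4-methylbenzenesulfonate F1.
- Isobutyryl chloride and pyridine should acylate the phenol only, the tertiary alcohol being inert, to give (2R)-2-Ar'-2-hydroxybut-3-en-1-yl 4-methylbenzenesulfonate F2.
- KN(SiMe3)2 in THF at -78 °C should close the ring to (2R)-2-Ar'-2-vinyloxirane F3; this relies on 3-exo-tet displacement of the tosylate being faster than acyl transfer to the hindered tertiary alkoxide.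
- Ozonolysis with PPh3 work-up passes through the ozonide 3-[(2R)-2-Ar'-oxiran-2-yl]-1,2,4-trioxolane F4 and the aldehyde (2R)-2-Ar'-oxirane-2-carbaldehyde F5, and NaBH4 at -78 °C should give [(2S)-2-Ar'-oxiran-2-yl]methanol F6.
- DMAP-catalysed pentanoylation as in step 10 comes back to the route at 23.

Step 6. The ortho-silyloxyaryl group may lower the enantioselectivity, or 14 may ionise again under the catalyst and lose enantiomeric purity with time. The fallback sets the same stereocenter by reagent-controlled epoxidation of an allylic alcohol.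
- It sets out from bromide 4: Stille coupling with 2-(tributylstannyl)prop-2-en-1-ol (Pd(PPh3)4, DMF, 80 °C) should give 2-Ar-prop-2-en-1-ol F7.
- Sharpless asymmetric epoxidation (Ti(O-i-Pr)4, L-(+)-diethyl tartrate, t-BuOOH, 4 Å molecular sieves, CH2Cl2, -20 °C) should deliver epoxy alcohol 20, where the route is rejoined before step 10.

Step 4. Proton transfer from the acidic CH2Cl group of amide 5 to the hindered aryllithium may outrun acyl substitution and return the debrominated arene. The fallback builds the oxirane from an enone instead of a chloroketone.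
- It sets out from bromide 4, with aryllithium 6 formed as before: addition to acrolein at -78 °C should give racemic 1-Ar-prop-2-en-1-ol F8.
- MnO2 in CH2Cl2 should oxidise it to 1-Ar-prop-2-en-1-one F9, which is used at once.
- Corey-Chaykovsky methylene transfer to the carbonyl group with dimethylsulfonium methylide (trimethylsulfonium iodide, KN(SiMe3)2, THF, -10 °C) comes back to the route at racemic oxirane 12.

**Further compounds**
F1 | step 11 | (2R)-2-hydroxy-2-{2-hydroxy-4-[(tert-butyldimethylsilyloxy)methyl]phenyl}but-3-en-1-yl 4-methylbenzenesulfonate | C=C[C@@](O)(c1ccc(CO[Si](C)(C)C(C)(C)C)cc1O)COS(=O)(=O)c1ccc(C)cc1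
F2 | step 11 | (2R)-2-Ar'-2-hydroxybut-3-en-1-yl 4-methylbenzenesulfonate | C=C[C@@](O)(c1ccc(CO[Si](C)(C)C(C)(C)C)cc1OC(=O)C(C)C)COS(=O)(=O)c1ccc(C)cc1
F3 | step 11 | (2R)-2-Ar'-2-vinyloxirane | C=C[C@@]1(c2ccc(CO[Si](C)(C)C(C)(C)C)cc2OC(=O)C(C)C)CO1
F4 | step 11 | 3-[(2R)-2-Ar'-oxiran-2-yl]-1,2,4-trioxolane | C1(OOCO1)[C@@]2(c3ccc(CO[Si](C)(C)C(C)(C)C)cc3OC(=O)C(C)C)CO2
F5 | step 11 | (2R)-2-Ar'-oxirane-2-carbaldehyde | O=C[C@@]1(c2ccc(CO[Si](C)(C)C(C)(C)C)cc2OC(=O)C(C)C)CO1
F6 | step 11 | [(2S)-2-Ar'-oxiran-2-yl]methanol | OC[C@@]1(c2ccc(CO[Si](C)(C)C(C)(C)C)cc2OC(=O)C(C)C)CO1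
F7 | step 6 | 2-Ar-prop-2-en-1-ol | C=C(CO)c1ccc(CO[Si](C)(C)C(C)(C)C)cc1O[Si](C(C)C)(C(C)C)C(C)C
F8 | step 4 | racemic 1-Ar-prop-2-en-1-ol | C=CC(O)c1ccc(CO[Si](C)(C)C(C)(C)C)cc1O[Si](C(C)C)(C(C)C)C(C)C
F9 | step 4 | 1-Ar-prop-2-en-1-one | C=CC(=O)c1ccc(CO[Si](C)(C)C(C)(C)C)cc1O[Si](C(C)C)(C(C)C)C(C)C
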